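**Strategy.** The target is the cis-(2S,3R)-2,3-diaryl-2,3-dihydrobenzofuran. Everything rests on disconnecting the aryl ether bond O1–C7a: the secondary alcohol oxygen on C2 is joined to C7a of the benzo ring by intramolecular palladium-catalysed etherification of an aryl chloride. The step exploits that C7a and C4 are the two ortho carbons flanking C3a, with C6–O para to it, so a symmetric 2,6-dichloro-4-benzyloxyphenyl group serves: either chloride closes the furan ring, the other remains at C4 for attachment of the 4-hydroxyphenethyl arm. The open-chain (1S,2R)-triarylethanol precursor, with both stereocentres already in place, comes from one enantioselective conjunctive cross-coupling.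

Key step: step 7

Remark: in step 6 the (Rp,Rp) enantiomer of MandyPhos is assumed to deliver the (1S,2R) series; should the catalyst prefer the other alkene face, the (Sp,Sp) ligand is used and nothing else changes.

**Step 1**
Reactants: 1 2,6-dichloro-4-hydroxybenzaldehyde
Product: 2 4-(benzyloxy)-2,6-dichlorobenzaldehyde
Conditions: BnBr, K2CO3, DMF, rt
Reagents that add atoms: benzyl bromide, BrCc1ccccc1
Why: Williamson ether synthesis (SN2 O-alkylation) of the acidic, formyl-activated phenoxide; no stereocentre is involved.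

**Step 2**
Reactants: 2 4-(benzyloxy)-2,6-dichlorobenzaldehyde
Product: 3 5-(benzyloxy)-1,3-dichloro-2-[(E)-2-iodoethenyl]benzene
Conditions: CrCl2, CHI3, THF, 0 °C to rt
Reagents that add atoms: iodoform, IC(I)I
Why: Takai olefination: the geminal dichromium reagent formed from CHI3 and divalent chromium adds to the aldehyde and anti elimination from the favoured adduct should give the E iodoalkene, while the aryl chlorides and the benzyl ether are inert.

**Step 3**
Reactants: 4 acenaphthoquinone (acenaphthylene-1,2-dione)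
Product: 5 cis-1,2-dimethyl-1,2-dihydroacenaphthylene-1,2-diol (meso; "mac diol")
Conditions: Al(CH3)3, toluene, 0 °C to rt; aqueous work-up; recrystallisation
Reagents that add atoms: trimethylaluminium, C[Al](C)C
Why: Double 1,2-addition of methyl to the 1,2-diketone; the second methyl is expected to enter anti to the bulky aluminium alkoxide, i.e. syn to the first methyl, which gives the cis diol needed for a cyclic boronic ester, and any trans diol is removed on recrystallisation.

**Step 4**
Reactants: 6 4-(benzyloxy)phenylboronic acid, 5 cis-1,2-dimethyl-1,2-dihydroacenaphthylene-1,2-diol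
Product: 7 4-(benzyloxy)phenylboronic acid cis-1,2-dimethylacenaphthene-1,2-diyl ester (aryl-B(mac))
Conditions: MgSO4, CH2Cl2, rt
Reagents that add atoms: none
Why: Boronic ester condensation of a boronic acid with a cis-1,2-diol, driven by removal of water.

**Step 5**
Reactants: 8 3,5-bis(benzyloxy)phenol
Product: 9 3,5-bis(benzyloxy)phenyl trifluoromethanesulfonate
Conditions: Tf2O, pyridine, CH2Cl2, 0 °C
Reagents that add atoms: trifluoromethanesulfonic anhydride, O=S(=O)(OS(=O)(=O)C(F)(F)F)C(F)(F)F
Why: O-Sulfonylation of the phenol, giving the aryl electrophile for step 6.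

**Step 6**
Reactants: 3 5-(benzyloxy)-1,3-dichloro-2-[(E)-2-iodoethenyl]benzene, 7 aryl-B(mac), 9 3,5-bis(benzyloxy)phenyl trifluoromethanesulfonate
Product: 13 (1S,2R)-1-[4-(benzyloxy)phenyl]-2-[4-(benzyloxy)-2,6-dichlorophenyl]-2-[3,5-bis(benzyloxy)phenyl]ethan-1-ol, via alkenyllithium 10 (not isolated), via lithium alkenyl(aryl)borate 11 (not isolated), via secondary boronic ester 12 (not isolated)
Conditions: 3, t-BuLi (2 equiv), Et2O, −78 °C; then 7, −78 °C to rt; then Pd(OAc)2 (3 mol %), (Rp,Rp)-MandyPhos (3.6 mol %), 9, NaOSO2CF3, THF, 60 °C; then NaOH, H2O2, 0 °C to rt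
Reagents that add atoms: hydrogen peroxide, OO
Why: Palladium-catalysed conjunctive cross-coupling of a β-substituted alkenylboron ate complex: iodine–lithium exchange with retention of the E geometry and addition to 7 give borate 11, the cationic arylpalladium species from 9 binds one alkene face and triggers 1,2-migration of the 4-(benzyloxy)phenyl group from boron to the α-carbon anti to palladium, C–C reductive elimination with retention places the 3,5-bis(benzyloxy)phenyl group on the β-carbon, so the E geometry fixes the relative configuration (the one that becomes cis in the ring), the chiral bisphosphine fixes the absolute configuration, and stereoretentive oxidation of the C–B bond gives 13.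

**Step 7**
Reactants: 13 (1S,2R)-1-[4-(benzyloxy)phenyl]-2-[4-(benzyloxy)-2,6-dichlorophenyl]-2-[3,5-bis(benzyloxy)phenyl]ethan-1-ol
Product: 14 (2S,3R)-6-(benzyloxy)-2-[4-(benzyloxy)phenyl]-3-[3,5-bis(benzyloxy)phenyl]-4-chloro-2,3-dihydro-1-benzofuran
Conditions: Pd(OAc)2 (5 mol %), rac-2-(di-tert-butylphosphino)-1,1'-binaphthyl (6 mol %), Cs2CO3, toluene, 80 °C
Reagents that add atoms: none
Why: Zerovalent palladium inserts into one of the two C–Cl bonds of the 2,6-dichloroaryl group, the caesium alkoxide of the C2 hydroxyl replaces chloride on divalent palladium to give a six-membered aryl(alkoxo)palladacycle, and C–O reductive elimination forms the O1–C7a bond. The closest known reaction type is the Buchwald–Hartwig intramolecular etherification of aryl halides with secondary alcohols, which leaves the configuration of the carbinol carbon untouched. The only ring closed is the dihydrofuran ring, formally a 5-exo closure of the alkoxide oxygen onto the ortho carbon by way of the six-membered palladacycle. No new stereocentre is formed: no bond to C2 or C3 is broken, so the cis (2S,3R) arrangement set in step 6 is carried through. The step needs C–O reductive elimination to win over β-hydride elimination to the aryl ketone and over C–H arylation of the neighbouring aryl rings, which the bulky electron-rich di-tert-butylbiarylphosphine and the unstrained five-membered product should secure. Site selectivity is no issue because the two chlorides are homotopic (rotation about C3–C3a), so either closure gives the same product and the surviving chloride sits at C4.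

**Step 8**
Reactants: 14 (2S,3R)-4-chloro dihydrobenzofuran, 15 4-(benzyloxy)styrene
Product: 17 (2S,3R)-6-(benzyloxy)-2-[4-(benzyloxy)phenyl]-4-{2-[4-(benzyloxy)phenyl]ethyl}-3-[3,5-bis(benzyloxy)phenyl]-2,3-dihydro-1-benzofuran, via alkylborane 16 (not isolated)
Conditions: 15, 9-BBN-H, THF, rt; then 14, Pd(OAc)2, SPhos, K3PO4, THF/H2O, 65 °C
Reagents that add atoms: none
Why: B-alkyl Suzuki–Miyaura coupling: anti-Markovnikov hydroboration of the styrene gives the primary alkylborane, whose alkyl group is transferred to the hindered aryl chloride under SPhos-ligated palladium; the stereocentres are remote from every bond made or broken.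

**Step 9**
Reactants: 17 pentabenzyl ether
Product: 18 5-[(2S,3R)-6-hydroxy-2-(4-hydroxyphenyl)-4-[2-(4-hydroxyphenyl)ethyl]-2,3-dihydro-1-benzofuran-3-yl]benzene-1,3-diol (target)
Conditions: H2 (1 atm), Pd/C, EtOAc/MeOH, rt, stopped at full debenzylation
Reagents that add atoms: none
Why: Catalytic hydrogenolysis of the five benzyl aryl ethers under neutral conditions, which avoids the acid-promoted opening of the C2–O1 bond (para-quinone methide) that would epimerise the cis isomer; the hindered cyclic benzylic ether is expected to be cleaved far more slowly than the primary O-benzyl groups.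

**Compound list**
1 | 2,6-dichloro-4-hydroxybenzaldehyde | O=Cc1c(Cl)cc(O)cc1Cl | starting material
2 | 4-(benzyloxy)-2,6-dichlorobenzaldehyde | O=Cc1c(Cl)cc(OCc2ccccc2)cc1Cl | intermediate
3 | 5-(benzyloxy)-1,3-dichloro-2-[(E)-2-iodoethenyl]benzene | I/C=C/c1c(Cl)cc(OCc2ccccc2)cc1Cl | intermediate
4 | acenaphthoquinone | O=C1C(=O)c2cccc3cccc1c23 | starting material
5 | cis-1,2-dimethyl-1,2-dihydroacenaphthylene-1,2-diol (meso, mac diol) | C[C@@]1(O)c2cccc3cccc(c23)[C@]1(C)O | intermediate
6 | 4-(benzyloxy)phenylboronic acid | OB(O)c1ccc(OCc2ccccc2)cc1 | starting material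
7 | 4-(benzyloxy)phenylboronic acid cis-1,2-dimethylacenaphthene-1,2-diyl ester | C[C@@]1(OB(c4ccc(OCc5ccccc5)cc4)O6)c2cccc3cccc(c23)[C@@]16C | intermediate
8 | 3,5-bis(benzyloxy)phenol | Oc1cc(OCc2ccccc2)cc(OCc2ccccc2)c1 | starting material
9 | 3,5-bis(benzyloxy)phenyl trifluoromethanesulfonate | FC(F)(F)S(=O)(=O)Oc1cc(OCc2ccccc2)cc(OCc2ccccc2)c1 | intermediate
10 | (E)-2-[4-(benzyloxy)-2,6-dichlorophenyl]ethenyllithium | [Li]/C=C/c1c(Cl)cc(OCc2ccccc2)cc1Cl | intermediate
11 | lithium {(E)-2-[4-(benzyloxy)-2,6-dichlorophenyl]ethenyl}[4-(benzyloxy)phenyl]borate of the mac diol | [Li+].C[C@@]1(O[B-](/C=C/c4c(Cl)cc(OCc5ccccc5)cc4Cl)(c4ccc(OCc5ccccc5)cc4)O6)c2cccc3cccc(c23)[C@@]16C | intermediate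
12 | mac boronic ester carrying the (1S,2R)-1-[4-(benzyloxy)phenyl]-2-[4-(benzyloxy)-2,6-dichlorophenyl]-2-[3,5-bis(benzyloxy)phenyl]ethyl group on boron | Clc1cc(OCc2ccccc2)cc(Cl)c1[C@@H](c1cc(OCc2ccccc2)cc(OCc2ccccc2)c1)[C@@H](c1ccc(OCc2ccccc2)cc1)B1O[C@]2(C)c3cccc4cccc(c34)[C@]2(C)O1 | intermediate
13 | (1S,2R)-1-[4-(benzyloxy)phenyl]-2-[4-(benzyloxy)-2,6-dichlorophenyl]-2-[3,5-bis(benzyloxy)phenyl]ethan-1-ol | Clc1cc(OCc2ccccc2)cc(Cl)c1[C@@H](c1cc(OCc2ccccc2)cc(OCc2ccccc2)c1)[C@@H](c1ccc(OCc2ccccc2)cc1)O | intermediate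
14 | (2S,3R)-6-(benzyloxy)-2-[4-(benzyloxy)phenyl]-3-[3,5-bis(benzyloxy)phenyl]-4-chloro-2,3-dihydro-1-benzofuran | Clc1cc(OCc2ccccc2)cc2c1[C@@H](c1cc(OCc3ccccc3)cc(OCc3ccccc3)c1)[C@@H](c1ccc(OCc3ccccc3)cc1)O2 | intermediate
15 | 4-(benzyloxy)styrene | C=Cc1ccc(OCc2ccccc2)cc1 | starting material
16 | 9-{2-[4-(benzyloxy)phenyl]ethyl}-9-borabicyclo[3.3.1]nonane | C1CC2CCCC(C1)B2CCc1ccc(OCc2ccccc2)cc1 | intermediate
17 | (2S,3R)-6-(benzyloxy)-2-[4-(benzyloxy)phenyl]-4-{2-[4-(benzyloxy)phenyl]ethyl}-3-[3,5-bis(benzyloxy)phenyl]-2,3-dihydro-1-benzofuran | c1ccc(COc2ccc(CCc3cc(OCc4ccccc4)cc4c3[C@@H](c3cc(OCc5ccccc5)cc(OCc5ccccc5)c3)[C@@H](c3ccc(OCc5ccccc5)cc3)O4)cc2)cc1 | intermediate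
18 | 5-[(2S,3R)-6-hydroxy-2-(4-hydroxyphenyl)-4-[2-(4-hydroxyphenyl)ethyl]-2,3-dihydro-1-benzofuran-3-yl]benzene-1,3-diol | Oc1ccc(CCc2cc(O)cc3c2[C@@H](c2cc(O)cc(O)c2)[C@@H](c2ccc(O)cc2)O3)cc1 | target

**Step count.** Total: 9 steps. Longest linear sequence: 6 steps (steps 1, 2, 6, 7, 8, 9).

**Steps most likely to fail**

Step 6. The 1,2-metallate shift may lose to direct transmetalation (plain Suzuki–Miyaura transfer of the alkenyl or aryl group) because the alkene of borate 11 is shielded by the 2,6-dichloroaryl group, and face selection by the catalyst may be incomplete. The fallback sets out from 3 and uses substrate control followed by resolution. Suzuki–Miyaura coupling of 3 with commercial 3,5-bis(benzyloxy)phenylboronic acid (Pd(PPh3)4, K2CO3, dioxane/H2O) should give 5-(benzyloxy)-2-{(E)-2-[3,5-bis(benzyloxy)phenyl]ethenyl}-1,3-dichlorobenzene F1. Epoxidation with mCPBA (NaHCO3, CH2Cl2) should give the racemic trans-epoxide F2. BF3·OEt2 (CH2Cl2, −78 °C) should then effect a Meinwald rearrangement with aryl shift to 2-[4-(benzyloxy)-2,6-dichlorophenyl]-2-[3,5-bis(benzyloxy)phenyl]acetaldehyde F3. Addition of 4-(benzyloxy)phenylmagnesium bromide with CeCl3 (THF, −78 °C) under Felkin–Anh control, the 2,6-dichloroaryl group acting as the large substituent, should give the racemic (1S*,2R*) alcohol F4. Resolution of F4 by preparative chromatography on a chiral stationary phase comes back to the route at 13.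

Step 7. β-Hydride elimination from the palladium alkoxide (oxidation of the benzylic alcohol with reduction of the C–Cl bond) or C–H arylation onto a neighbouring aryl ring may outrun C–O reductive elimination. The fallback sets out from 13 and is metal-free. LiTMP (3 equiv, THF, −78 to 0 °C) should deprotonate the hydroxyl and then the ring C–H flanked by chlorine and benzyloxy; loss of LiCl gives the aryne lithium alkoxide F5. The alkoxide adds to the nearer aryne carbon (5-exo, the carbanion ending next to the benzyloxy group, the matched sense for a 3-alkoxyaryne), and protonation on work-up comes back to the route at 14.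

Step 9. Over-reduction, i.e. hydrogenolysis of the benzylic C2–O1 bond with opening of the dihydrofuran ring, may compete with removal of the last benzyl ethers. The fallback sets out from 17 and replaces hydrogenolysis by Lewis-acid debenzylation with a cation scavenger (BCl3, pentamethylbenzene, CH2Cl2, −78 °C, kept cold to avoid C2 epimerisation), coming back to the route at the target 18.

**Further compounds**
F1 | step 6 | 5-(benzyloxy)-2-{(E)-2-[3,5-bis(benzyloxy)phenyl]ethenyl}-1,3-dichlorobenzene | Clc1cc(OCc2ccccc2)cc(Cl)c1/C=C/c1cc(OCc2ccccc2)cc(OCc2ccccc2)c1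
F2 | step 6 | trans-2-[4-(benzyloxy)-2,6-dichlorophenyl]-3-[3,5-bis(benzyloxy)phenyl]oxirane (racemic; one enantiomer drawn) | Clc1cc(OCc2ccccc2)cc(Cl)c1[C@@H]1[C@H](O1)c1cc(OCc2ccccc2)cc(OCc2ccccc2)c1
F3 | step 6 | 2-[4-(benzyloxy)-2,6-dichlorophenyl]-2-[3,5-bis(benzyloxy)phenyl]acetaldehyde (racemic) | O=CC(c1c(Cl)cc(OCc2ccccc2)cc1Cl)c1cc(OCc2ccccc2)cc(OCc2ccccc2)c1
F4 | step 6 | racemic (1S*,2R*)-1-[4-(benzyloxy)phenyl]-2-[4-(benzyloxy)-2,6-dichlorophenyl]-2-[3,5-bis(benzyloxy)phenyl]ethan-1-ol (the (1S,2R) enantiomer drawn) | Clc1cc(OCc2ccccc2)cc(Cl)c1[C@@H](c1cc(OCc2ccccc2)cc(OCc2ccccc2)c1)[C@@H](c1ccc(OCc2ccccc2)cc1)O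
F5 | step 7 | lithium alkoxide of the aryne formed from 13 by loss of HCl (5-(benzyloxy)-3-chloro-1,2-didehydrobenzene ring) | [Li+].ClC1=C([C@@H](c2cc(OCc3ccccc3)cc(OCc3ccccc3)c2)[C@@H](c2ccc(OCc3ccccc3)cc2)[O-])C#CC(OCc2ccccc2)=C1
F0 | step 9 | none | none
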